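**Plan**

Numbering: ring A carries C1 OMe, C2 Me, C3 OH, C4 CH2 bridge, C5 OMe, C6 isobutyryl. Ring B carries C1' bridge, C2' OH, C3' Me, C4' OH, C5' isobutyryl, C6' OH.
Enabling feature: in ring B, C2'-C3'(Me)-C4' is a methylmalonyl unit. C1'-C6'-C5' plus the isobutyryl carbonyl is a 1,3-diketone whose terminal carbon C1' already holds the ring A benzyl group, so ring B is cut at C1'-C2' and C4'-C5'.
Earlier cuts: C5'-C6' (Claisen condensation of a ring A propanoate with 3-methylbutan-2-one), C6-acyl on ring A (Friedel-Crafts), and C4-CH2 on ring A (acrylic acid annulation).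
Forward: ring A is bought as an arene. A dihydrocoumarin ring is closed on it to deliver the bridge CH2, C1' and C6' and to mask O3, then acylated and opened again. The chain is lengthened to the diketone and bis-silylated, ring B is closed last, and the benzyl group is removed.
Stereochemistry: the target has no stereocentre. Enol ether geometries and the transient sp3 centres of the ring closure are erased by aromatisation.

Key step: step 8

Remark on the chemistry: Ar stands for 2-(benzyloxy)-4,6-dimethoxy-3-methyl-5-(2-methylpropanoyl)phenyl. The silyl enol ether double bonds are assumed to be Z, the arrangement expected from the chelated enol. This geometry has no bearing on the outcome because it is lost in the ring closure. Diketones and phenols are drawn in one tautomeric form.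

**Route**

Step 1
Reactants: 1 2-hydroxy-4,6-dimethoxybenzaldehyde
Product: 2 3,5-dimethoxy-2-methylphenol
Conditions: H2 (3 atm), 10% Pd/C, AcOH, rt
Reagents that add atoms: none
Why: Catalytic hydrogenolysis of an electron-rich ortho-hydroxybenzaldehyde, in which the aldehyde is reduced to a benzylic alcohol that three oxygen donors make labile enough for C-O hydrogenolysis to the methyl group in acidic medium.

Step 2
Reactants: 2 3,5-dimethoxy-2-methylphenol; 3 acrylic acid
Product: 4 5,7-dimethoxy-8-methylchroman-2-one
Conditions: 3 (1.1 equiv), Amberlyst-15, hydroquinone (trace), toluene, reflux, Dean-Stark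
Reagents that add atoms: none
Why: Acid-catalysed tandem Friedel-Crafts conjugate alkylation and lactonisation, the known dihydrocoumarin synthesis from phenols and acrylic acid over sulfonic acid resins, should engage the ring carbon ortho to OH and para to OMe, which is the less crowded of the two free sites and the only one from which the lactone can close.

Step 3
Reactants: 4 5,7-dimethoxy-8-methylchroman-2-one; 5 2-methylpropanoyl chloride
Product: 6 5,7-dimethoxy-8-methyl-6-(2-methylpropanoyl)chroman-2-one
Conditions: 5 (1.2 equiv), AlCl3 (2.5 equiv), CH2Cl2, -10 to 0 °C; ice, 1 M HCl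
Reagents that add atoms: none
Why: Friedel-Crafts acylation at the single free ring position, which lies ortho to both methoxy groups and para to the lactone oxygen as in the acylation of phloroglucinol ethers, with the lactone masking O3 and low temperature with short contact sparing the methyl ethers next to the new ketone.

Step 4
Reactants: 6 5,7-dimethoxy-8-methyl-6-(2-methylpropanoyl)chroman-2-one
Product: 8 methyl 3-Ar-propanoate, via ring-opened hydroxy ester 7 (not isolated)
Conditions: K2CO3, BnBr (2 equiv), MeOH-acetone, reflux
Reagents that add atoms: methanol CO; benzyl bromide BrCc1ccccc1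
Why: One-flask transesterification and Williamson etherification, the standard opening of dihydrocoumarins, in which methoxide opens the aryl lactone and the released phenoxide is trapped irreversibly by benzyl bromide.

Step 5
Reactants: 8 methyl 3-Ar-propanoate; 9 3-methylbutan-2-one
Product: 10 1-Ar-6-methylheptane-3,5-dione
Conditions: 9 (3 equiv), NaH (4 equiv), THF, reflux; 1 M HCl
Reagents that add atoms: none
Why: Crossed Claisen condensation of a methyl ketone with an ester, in which only acylation at the CH3 group gives a diketone that can be deprotonated so that the equilibria drain to its sodium salt, while the ring A ketone, shielded by two ortho methoxy groups, can at most enolise and is restored on quenching.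

Step 6
Reactants: 10 1-Ar-6-methylheptane-3,5-dione
Product: 12 (2Z,4Z)-1-Ar-6-methyl-3,5-bis(trimethylsilyloxy)hepta-2,4-diene, via monosilyl enol ether 11 (not isolated)
Conditions: Me3SiOTf (2.2 equiv), Et3N (3 equiv), Et2O, 0 to 20 °C; decant, pentane, filter under argon, concentrate, use at once
Reagents that add atoms: trimethylsilyl trifluoromethanesulfonate C[Si](C)(C)OS(=O)(=O)C(F)(F)F
Why: Soft enolisation with a silyl triflate and a tertiary amine, the known one-flask conversion of 1,3-diketones into 1,3-bis(silyloxy)dienes, in which the vinylogous ester oxygen of 11 is far more basic than the twisted ring A ketone and takes the second silyl group, after which Et3N should remove the accessible CH2 proton rather than the isopropyl methine, whose loss would give a strained, non-planar tetrasubstituted diene.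

Step 7
Reactants: 13 methylmalonic acid
Product: 14 methylmalonyl dichloride
Conditions: SOCl2 (4 equiv, neat), 50 to 60 °C; distil at reduced pressure
Reagents that add atoms: thionyl chloride O=S(Cl)Cl
Why: Standard conversion of a malonic acid into its dichloride with thionyl chloride, held at moderate temperature to avoid decarboxylation and loss of HCl to the ketene.

Step 8
Reactants: 12 (2Z,4Z)-1-Ar-6-methyl-3,5-bis(trimethylsilyloxy)hepta-2,4-diene; 14 methylmalonyl dichloride
Product: 17 target O3 benzyl ether, 1-[3-(Ar-methyl)-2,4,6-trihydroxy-5-methylphenyl]-2-methylpropan-1-one, via acyclic acid chloride 15 (not isolated), via cyclohexanetrione tautomer 16 (not isolated)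
Conditions: 12 and 14 (1.0 equiv) added together by syringe pump to CH2Cl2 (final 0.01 M), -78 to 20 °C; evaporate Me3SiCl; THF-1 M HCl, rt
Reagents that add atoms: none
Why: Proposed new method: the terminal carbon C1' of the 1,3-bis(silyloxy)diene, its most nucleophilic site, attacks one acyl chloride of 14 and sheds Me3SiCl to give 15 (bond C1'-C2'), after which the surviving silyl enol ether carbon C5' attacks the second acyl chloride, sheds the second Me3SiCl (bond C4'-C5') and gives trione 16, the keto tautomer of arene 17. The closest known reaction types are the Effenberger cyclisation of simple ketone enol ethers with malonyl dichlorides to cyclohexane-1,3,5-triones and phloroglucinols, and the uncatalysed terminal C-acylation of 1,3-bis(silyl enol ethers) with acid chlorides; their union on an acyclic, diketone-derived diene with a substituted malonyl dichloride has not been shown. Ring B closes in a 6-(enolexo)-exo-trig mode, and the transient centres at C1', C3' and C5' vanish on enolisation, so no stereocentre has to be controlled. The closure must go through carbon rather than oxygen: the enol oxygen on the isobutyryl side is capped by silicon, no base is present to raise the nucleophilicity of the C6' enol oxygen, and only closure at C5' is rewarded by aromatisation. The second acylation must also be intramolecular, which high dilution and the six-atom spacing of C5' and C4' in 15 secure. Ring A stays a spectator because all six of its positions are substituted, O3 is benzylated and its ketone is shielded by two ortho methoxy groups.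

Step 9
Reactants: 17 target O3 benzyl ether
Product: 18 target, 1-[3-{[2-hydroxy-4,6-dimethoxy-3-methyl-5-(2-methylpropanoyl)phenyl]methyl}-2,4,6-trihydroxy-5-methylphenyl]-2-methylpropan-1-one
Conditions: H2 (1 atm), 10% Pd/C, EtOAc-MeOH, rt
Reagents that add atoms: none
Why: Hydrogenolysis of an aryl benzyl ether under neutral conditions, which should leave the hindered ring A ketone, the vinylogous-acid ketone of ring B and the diarylmethane link untouched and offers neither acid nor base that could scramble the methylene bridge.

**Compound list**

1 | 2-hydroxy-4,6-dimethoxybenzaldehyde | COc1cc(O)c(C=O)c(OC)c1 | starting material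
2 | 3,5-dimethoxy-2-methylphenol | COc1cc(O)c(C)c(OC)c1 | intermediate
3 | acrylic acid | C=CC(=O)O | starting material
4 | 5,7-dimethoxy-8-methylchroman-2-one | COc1cc(OC)c2c(c1C)OC(=O)CC2 | intermediate
5 | 2-methylpropanoyl chloride | CC(C)C(=O)Cl | starting material
6 | 5,7-dimethoxy-8-methyl-6-(2-methylpropanoyl)chroman-2-one | COc1c(C(=O)C(C)C)c(OC)c2c(c1C)OC(=O)CC2 | intermediate
7 | methyl 3-[2-hydroxy-4,6-dimethoxy-3-methyl-5-(2-methylpropanoyl)phenyl]propanoate (present as its potassium phenoxide, not isolated) | COC(=O)CCc1c(O)c(C)c(OC)c(C(=O)C(C)C)c1OC | intermediate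
8 | methyl 3-[2-(benzyloxy)-4,6-dimethoxy-3-methyl-5-(2-methylpropanoyl)phenyl]propanoate | COC(=O)CCc1c(OCc2ccccc2)c(C)c(OC)c(C(=O)C(C)C)c1OC | intermediate
9 | 3-methylbutan-2-one | CC(C)C(C)=O | starting material
10 | 1-[2-(benzyloxy)-4,6-dimethoxy-3-methyl-5-(2-methylpropanoyl)phenyl]-6-methylheptane-3,5-dione | CC(C)C(=O)CC(=O)CCc1c(OCc2ccccc2)c(C)c(OC)c(C(=O)C(C)C)c1OC | intermediate
11 | (4Z)-7-Ar-2-methyl-5-(trimethylsilyloxy)hept-4-en-3-one (one of two interconverting regioisomers, not isolated) | CC(C)C(=O)/C=C(\O[Si](C)(C)C)CCc1c(OCc2ccccc2)c(C)c(OC)c(C(=O)C(C)C)c1OC | intermediate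
12 | (2Z,4Z)-1-Ar-6-methyl-3,5-bis(trimethylsilyloxy)hepta-2,4-diene | CC(C)/C(O[Si](C)(C)C)=C/C(O[Si](C)(C)C)=C/Cc1c(OCc2ccccc2)c(C)c(OC)c(C(=O)C(C)C)c1OC | intermediate
13 | methylmalonic acid | CC(C(=O)O)C(=O)O | starting material
14 | methylmalonyl dichloride | CC(C(=O)Cl)C(=O)Cl | intermediate
15 | (6Z)-4-(Ar-methyl)-2,8-dimethyl-3,5-dioxo-7-(trimethylsilyloxy)non-6-enoyl chloride (racemic diastereomer mixture, not isolated) | CC(C)/C(O[Si](C)(C)C)=C/C(=O)C(Cc1c(OCc2ccccc2)c(C)c(OC)c(C(=O)C(C)C)c1OC)C(=O)C(C)C(=O)Cl | intermediate
16 | 2-(Ar-methyl)-4-methyl-6-(2-methylpropanoyl)cyclohexane-1,3,5-trione (stereoisomer mixture, not isolated) | CC(C)C(=O)C1C(=O)C(C)C(=O)C(Cc2c(OCc3ccccc3)c(C)c(OC)c(C(=O)C(C)C)c2OC)C1=O | intermediate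
17 | 1-[3-{[2-(benzyloxy)-4,6-dimethoxy-3-methyl-5-(2-methylpropanoyl)phenyl]methyl}-2,4,6-trihydroxy-5-methylphenyl]-2-methylpropan-1-one | COc1c(C)c(OCc2ccccc2)c(Cc2c(O)c(C)c(O)c(C(=O)C(C)C)c2O)c(OC)c1C(=O)C(C)C | intermediate
18 | 1-[3-{[2-hydroxy-4,6-dimethoxy-3-methyl-5-(2-methylpropanoyl)phenyl]methyl}-2,4,6-trihydroxy-5-methylphenyl]-2-methylpropan-1-one | COc1c(C)c(O)c(Cc2c(O)c(C)c(O)c(C(=O)C(C)C)c2O)c(OC)c1C(=O)C(C)C | target

**Step count**

Total step count: 9. Longest linear sequence: 8 steps (steps 1 to 6, 8 and 9).

**Steps most likely to fail**

**Step 8.** Three things may go wrong: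
- The ring may close through the C6' enol oxygen instead of C5'.
- The dichloride may lose HCl to a ketene, and the acid set free may strip the silyl groups.
- The second acylation may turn intermolecular.

The fallback sets out from 12 and returns at 17. It splits the double acylation into two known operations with a differentiated three-carbon unit.
- Purchased 3-methoxy-2-methyl-3-oxopropanoic acid is converted with (COCl)2 and catalytic DMF into methyl 3-chloro-2-methyl-3-oxopropanoate F1.
- Diene 12 is acylated by F1 at its terminal carbon (CH2Cl2, -78 to 20 °C, then dilute HCl). This is the established route from bis(silyl enol ethers) to 1,3,5-tricarbonyl compounds, and it should give methyl 4-(Ar-methyl)-2,8-dimethyl-3,5,7-trioxononanoate F2.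
- NaOMe in MeOH, or Mg(OMe)2, then brings about Claisen (Dieckmann) closure of C5' onto the ester carbon C4'. This is the classical cyclisation of 3,5,7-triketo esters to acylphloroglucinols, and it should give 17.

The competing aldol closure cannot aromatise because C3' bears the methyl group. Material from step 8 that closed through oxygen is opened by the same methoxide treatment to F2 and joins this path. The benzyl group on O3 keeps the methylene bridge from scrambling in base.

**Step 6.** Enolisation may run toward the isopropyl methine, the ring A ketone may be partly silylated, and the diene may hydrolyse on handling.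

The fallback sets out from 8 and returns at 17. It fixes the position of both enol ethers by construction instead of by selective enolisation.
- Lithium 3-methylbut-1-ynide with BF3·OEt2 (THF, -78 °C) should convert ester 8 into 1-Ar-6-methylhept-4-yn-3-one F3.
- Conjugate addition of methanol (catalytic NaOMe, MeOH, rt) places the enol ether oxygen only on the isopropyl-bearing carbon and should give (4E)-1-Ar-5-methoxy-6-methylhept-4-en-3-one F4.
- Kinetic deprotonation (LDA, THF, -78 °C, then Me3SiCl) can then occur only at the alpha' CH2 and should give (2Z,4E)-1-Ar-5-methoxy-6-methyl-3-(trimethylsilyloxy)hepta-2,4-diene F5.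
- F5 takes the place of 12 in step 8. The methyl enol ether is dealkylated by chloride after the second acylation, as in the parent Effenberger process.

**Step 2.** Acrylic acid may polymerise, a second alkylation may occur at the remaining ring position, or acylation may compete with conjugate alkylation.

The fallback sets out from 2 and returns at 4. It uses an alkyne in place of the alkene.
- Ethyl propiolate with catalytic Pd(OAc)2 in CF3CO2H-CH2Cl2 at rt (hydroarylation and lactonisation of electron-rich phenols) should give 5,7-dimethoxy-8-methylcoumarin F6. Its deactivated ring resists further alkylation.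
- H2 over 10% Pd/C in EtOAc then saturates the C3-C4 bond to give 4.

**Further compounds**

F1 | step 8 | methyl 3-chloro-2-methyl-3-oxopropanoate | COC(=O)C(C)C(=O)Cl
F2 | step 8 | methyl 4-(Ar-methyl)-2,8-dimethyl-3,5,7-trioxononanoate | COC(=O)C(C)C(=O)C(Cc1c(OCc2ccccc2)c(C)c(OC)c(C(=O)C(C)C)c1OC)C(=O)CC(=O)C(C)C
F3 | step 6 | 1-Ar-6-methylhept-4-yn-3-one | CC(C)C#CC(=O)CCc1c(OCc2ccccc2)c(C)c(OC)c(C(=O)C(C)C)c1OC
F4 | step 6 | (4E)-1-Ar-5-methoxy-6-methylhept-4-en-3-one | CO/C(C(C)C)=C/C(=O)CCc1c(OCc2ccccc2)c(C)c(OC)c(C(=O)C(C)C)c1OC
F5 | step 6 | (2Z,4E)-1-Ar-5-methoxy-6-methyl-3-(trimethylsilyloxy)hepta-2,4-diene | CO/C(C(C)C)=C/C(O[Si](C)(C)C)=C/Cc1c(OCc2ccccc2)c(C)c(OC)c(C(=O)C(C)C)c1OC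
F6 | step 2 | 5,7-dimethoxy-8-methylcoumarin | COc1cc(OC)c2ccc(=O)oc2c1C
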